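In a one-step world X goes to J with a single pseudo-first-order constant k′, and one number per flask tells the whole run; this flask has more steps, but I try to reduce it to that number.

    X + G ⇌ X.G (K1 = 3700 /M, k1 = 6000 /M/s)
    X.G → G + J (k2 = 6.6 /s)
    G + E ⇌ G.E, settled at all times (K3 = 2.1 × 10⁵ /M)
    J → D (k4 = 0.031 /s)

in all of them: X 0.0010 M; E 14 µM; time 5.0 min
- red: G 2.0 µM
- grey: G 3.0 µM
- teal: G 5.0 µM

* [J] at the end for red, grey, teal, in this order
* the course of these numbers from the first flask to the last (falls, then rises / rises all the way / hardly changes / falls all the way / rises, then falls)

- "hardly changes" means that all values lie within two and a half points (for a concentration: within two and a half percent of the largest)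
- run time (red): 5.0 min

X.G leaves by falling back at 1.62 /s and by turning over at 6.6 /s, and their sum over 6000 /M/s gives the Michaelis constant Km = 1.37 mM, so free G consumes X with a second-order constant of 4820 /M/s. Free G counts as one part against 2.94 parts of G.E and, with X at its charge, 0.730 parts of X.G. I solve the two ends of the range of X, a free share of 21.4% with X at its charge and 25.4% with X at zero, and join them by the mean, 23.4%.

Then k′ times the run time reads 0.676 for red, 1.01 for grey and 1.69 for teal. Because the half-life of J, 0.37 min, is shorter than the run, J tracks its source: k′ times [X] at the end of the run, over the difference between 0.031 /s and k′. That gives 39.9 µM, 44.4 µM and 41.0 µM, a row that rises and then falls.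

The weak link is E held at its charge. I reckon that G.E holds about 63.0% of the catalyst, so I take teal to lose 3.15 µM of its E, more than red's 1.26 µM, and free G to gain. Reforged, the values become 0.721, 1.12 and 2.00; each is the run clock τ of its flask, the number of e-foldings of X in the run. I commit to 40.9 µM, 44.7 µM and 37.0 µM.

The forecast gives 4.180 × 10⁻⁵ M, 4.710 × 10⁻⁵ M and 4.020 × 10⁻⁵ M, rises, then falls, on the ground, said of J, that “it tracks the slowly falling rate”; its teal value stands above mine.

The flask gives 4.16 × 10⁻⁵ M, 4.70 × 10⁻⁵ M and 3.98 × 10⁻⁵ M, rises, then falls, with the row turning at 3.2 µM of G. The half-life of J at the end of red, 0.37 min, is short against the run of 5.0 min, and red ends with J at 4.16% of the X charged beside D at 45.6%. The clock reads X: exp(−τ) is 48.6% for red, where 50% is left, and 13.5% for teal, where 13% is left.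

(All constants stand for no real mixture; what happens was integrated by code.)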